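**Retrosynthetic overview**

- The strategy rests on the pyranone ring O1–C2–C3–C4–C4a–C8a of the target isoflavone. C3, which carries the aryl group and sits next to the C4 carbonyl, is the nucleophilic α-carbon of a masked enaminone; C2, next to O1, is its β-carbon and becomes iminium-like after oxidation. The C3–C1' bond and the O1–C2 bond can therefore be made in one operation.
- Disconnecting C3–C1' and O1–C2 together leads to an ortho-hydroxyaryl enaminone (ring A plus C4, C3, C2) and a 3,4,5-trimethoxyphenyl radical, generated from the arenediazonium tetrafluoroborate.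
- The enaminone comes from 2-hydroxy-3,4,5-trimethoxyacetophenone and DMF dimethyl acetal (supplies C2); the acetophenone comes from 2,3,4-trimethoxyphenol and acetic anhydride by Fries rearrangement (supplies C4 and C3); the diazonium salt comes from 3,4,5-trimethoxyaniline.
- Ring order: rings A and C are bought intact; the pyranone ring is the only ring built and closes last, in the key step.

Key step: step 4

Remark: the target has no stereocentre and no hindered axis, so it is achiral; the structure given is its only stereoisomer and the route needs no stereocontrol.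

**Route**

Step 1
Reactants: 1 2,3,4-trimethoxyphenol; 2 acetic anhydride
Product: 5 1-(2-hydroxy-3,4,5-trimethoxyphenyl)ethan-1-one, via 2,3,4-trimethoxyphenyl acetate 3 (not isolated), via difluoroboron chelate 4 (not isolated)
Conditions: Ac2O (1.2 equiv), BF3·OEt2 (4 equiv, neat), 0 °C → 80 °C; then H2O/EtOH, 80 °C
Reagents that add atoms: acetic anhydride (compound 2), CC(=O)OC(C)=O
Why: O-acetylation followed by BF3-promoted Fries rearrangement should deliver the acetyl group to the only free ortho carbon (the para position is blocked by OMe), because the six-membered O–BF2–O chelate 4 makes the ortho-hydroxy ketone the thermodynamic sink; hot aqueous ethanol then cleaves the chelate.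

Step 2
Reactants: 5 1-(2-hydroxy-3,4,5-trimethoxyphenyl)ethan-1-one; 6 N,N-dimethylformamide dimethyl acetal
Product: 7 (E)-3-(dimethylamino)-1-(2-hydroxy-3,4,5-trimethoxyphenyl)prop-2-en-1-one
Conditions: DMF-DMA (2 equiv), toluene, 100 °C; evaporate, crystallize
Reagents that add atoms: N,N-dimethylformamide dimethyl acetal (compound 6), COC(OC)N(C)C
Why: Aminomethylenation of a methyl ketone with an amide acetal (standard enaminone synthesis) should give the E-enaminone by enolate addition to the formamidinium ion and loss of methanol, while the phenol, held in a hydrogen bond to the carbonyl, stays free.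

Step 3
Reactants: 8 3,4,5-trimethoxyaniline
Product: 9 3,4,5-trimethoxybenzenediazonium tetrafluoroborate
Conditions: 48% aq. HBF4 (2.5 equiv), EtOH, 0 °C, then t-BuONO (1.2 equiv), 0 °C; precipitate with Et2O, dry cold in the dark
Reagents that add atoms: tert-butyl nitrite, CC(C)(C)ON=O; tetrafluoroboric acid, [H+].F[B-](F)(F)F
Why: Diazotization of a fully protonated primary arylamine with an alkyl nitrite and a non-nucleophilic acid should give the tetrafluoroborate, which precipitates and is stabilized by the donor methoxy groups.

Step 4
Reactants: 7 (E)-3-(dimethylamino)-1-(2-hydroxy-3,4,5-trimethoxyphenyl)prop-2-en-1-one; 9 3,4,5-trimethoxybenzenediazonium tetrafluoroborate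
Product: 12 6,7,8-trimethoxy-3-(3,4,5-trimethoxyphenyl)-4H-chromen-4-one, via iminium tetrafluoroborate adduct 10 (not isolated), via 2-(dimethylamino)isoflavanone 11 (not isolated)
Conditions: Ru(bpy)3Cl2·6H2O (2 mol%), degassed MeCN, N2, blue LEDs (455 nm), 25 °C; 9 (1.5 equiv) in MeCN by syringe pump over 3 h; then H2O work-up
Reagents that add atoms: none
Why: Excited Ru(II) should reduce 9 by single-electron transfer; N2 is lost and the 3,4,5-trimethoxyphenyl σ-radical adds to the electron-rich α-carbon of the push–pull alkene of 7 (future C3), giving an α-amino radical at the future C2 that is oxidized by Ru(III), or by a second molecule of 9 in a chain, to iminium ion 10. The closest known reaction type is the photoredox Meerwein-type C–H arylation of enaminones with arenediazonium salts, including its domino form that turns ortho-hydroxyaryl enaminones into 3-arylchromones. The pyranone ring closes by 6-exo-trig addition of the phenolic oxygen to the iminium carbon (the C=N+ bond is exocyclic to the new ring; should 10 first lose its C3 proton to give the α-aryl enaminone, the same O1–C2 bond forms by 6-endo-trig oxa-Michael addition), giving aminal 11, and E1cB loss of dimethylamine across C2–C3 then aromatizes the ring. No stereocentre is retained: the centres at C3 of 10 and at C2/C3 of 11 form racemic and are erased by the elimination. The step needs radical C-arylation at the α-carbon to outrun polar azo coupling at that carbon; this is secured because the α-carbon is the only enaminone carbon with a high HOMO coefficient, the single free position of ring A is meta to the hydroxyl and ortho to the acyl group and so is inert to the diazonium ion, and slow addition of the electron-rich, weakly electrophilic salt 9 under irradiation keeps its concentration low.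

**Compound list**

1 | 2,3,4-trimethoxyphenol | COc1ccc(O)c(OC)c1OC | starting material
2 | acetic anhydride | CC(=O)OC(C)=O | starting material
3 | 2,3,4-trimethoxyphenyl acetate | CC(=O)Oc1ccc(OC)c(OC)c1OC | intermediate (not isolated)
4 | difluoroboron chelate of 5 (2,2-difluoro-6,7,8-trimethoxy-4-methyl-1,3,2-benzodioxaborinine O→B chelate) | CC1=[O+][B-](F)(F)Oc2c(OC)c(OC)c(OC)cc21 | intermediate (not isolated)
5 | 1-(2-hydroxy-3,4,5-trimethoxyphenyl)ethan-1-one | CC(=O)c1cc(OC)c(OC)c(OC)c1O | intermediate
6 | N,N-dimethylformamide dimethyl acetal | COC(OC)N(C)C | starting material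
7 | (E)-3-(dimethylamino)-1-(2-hydroxy-3,4,5-trimethoxyphenyl)prop-2-en-1-one | CN(C)/C=C/C(=O)c1cc(OC)c(OC)c(OC)c1O | intermediate
8 | 3,4,5-trimethoxyaniline | COc1cc(N)cc(OC)c1OC | starting material
9 | 3,4,5-trimethoxybenzenediazonium tetrafluoroborate | COc1cc([N+]#N)cc(OC)c1OC.F[B-](F)(F)F | intermediate
10 | N-[3-(2-hydroxy-3,4,5-trimethoxyphenyl)-3-oxo-2-(3,4,5-trimethoxyphenyl)propylidene]-N-methylmethanaminium tetrafluoroborate (racemic) | C[N+](C)=CC(C(=O)c1cc(OC)c(OC)c(OC)c1O)c1cc(OC)c(OC)c(OC)c1.F[B-](F)(F)F | intermediate (not isolated)
11 | 2-(dimethylamino)-6,7,8-trimethoxy-3-(3,4,5-trimethoxyphenyl)chroman-4-one (racemic, mixture of diastereomers) | CN(C)C1Oc2c(OC)c(OC)c(OC)cc2C(=O)C1c1cc(OC)c(OC)c(OC)c1 | intermediate (not isolated)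
12 | 6,7,8-trimethoxy-3-(3,4,5-trimethoxyphenyl)-4H-chromen-4-one | COc1cc(-c2coc3c(OC)c(OC)c(OC)cc3c2=O)cc(OC)c1OC | target

**Step count**

Total: 4 steps. Longest linear sequence: 3 steps (steps 1, 2, 4); step 3 is the convergent branch.

**Steps most likely to fail**

1. Step 4. Polar azo coupling of the diazonium ion at the enaminone α-carbon, or hydrogen abstraction by the aryl radical from the medium, may outpace radical C–C bond formation. Fallback, setting out from 7: treatment with I2 (CHCl3, rt) should give, by iodination at the α-carbon, ring closure and loss of dimethylamine, 3-iodo-6,7,8-trimethoxy-4H-chromen-4-one F1. Suzuki–Miyaura coupling of F1 with commercial (3,4,5-trimethoxyphenyl)boronic acid (Pd(dppf)Cl2, K2CO3, dioxane/H2O, 80 °C) then comes back to the route at 12.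

2. Step 1. Intermolecular acyl transfer to the position para to the 2-methoxy group may compete with ortho migration, and cleavage of the boron chelate may be incomplete. Fallback, setting out from 1: O-methylation (MeI, K2CO3, acetone, reflux) should give 1,2,3,4-tetramethoxybenzene F2, whose two free positions are equivalent by symmetry. Friedel–Crafts acetylation (AcCl, AlCl3, CH2Cl2, 0 °C) gives 1-(2,3,4,5-tetramethoxyphenyl)ethan-1-one F3. Chelation-controlled cleavage of only the methoxy group ortho to the acetyl group (BCl3, CH2Cl2, −78 → 0 °C) comes back to the route at 5.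

3. Step 2. O-Methylation of the phenol by the amide acetal, or premature ring closure of the enaminone to the 3-unsubstituted chromone during isolation, may erode the material. Fallback, setting out from 5: Claisen formylation (HCO2Et, NaH 3 equiv, THF, 0 °C → rt, then AcOH quench) should give 2-hydroxy-6,7,8-trimethoxychroman-4-one F4, the cyclic hemiacetal of the β-keto aldehyde. Condensation of F4 with dimethylamine (2 M in THF, EtOH, rt → 50 °C) opens the hemiacetal and dehydrates to the enaminone, coming back to the route at 7.

**Further compounds**

F1 | step 4 | 3-iodo-6,7,8-trimethoxy-4H-chromen-4-one | COc1cc2c(=O)c(I)coc2c(OC)c1OC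
F2 | step 1 | 1,2,3,4-tetramethoxybenzene | COc1ccc(OC)c(OC)c1OC
F3 | step 1 | 1-(2,3,4,5-tetramethoxyphenyl)ethan-1-one | CC(=O)c1cc(OC)c(OC)c(OC)c1OC
F4 | step 2 | 2-hydroxy-6,7,8-trimethoxychroman-4-one (racemic) | OC1CC(=O)c2cc(OC)c(OC)c(OC)c2O1
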